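**Retrosynthetic overview**
1. Kanzonol V comes from fluoride desilylation of its bis(triisopropylsilyl) ether. That ether is an isomer of an open-chain diyne in which the two benzene rings (ring A, ring B) are joined only by a C≡C bridge.
2. One gold-catalysed operation closes both heterocycles. The furan ring forms first, by addition of the ring-A phenol O-H across the bridge alkyne. The pyran ring follows by formation of chromene C2-C3: a 1,5-hydride shift from an isopropyl ether C-H to an ethynyl group, then collapse of vinylgold carbon C3 onto oxocarbenium carbon C2.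
3. Enabling feature: pyran oxygen O1 stands on ring-B carbon C8a, between C8 (bearing the benzofuran) and C4a (bearing C4), and C2 with its two methyls is simply the methine carbon of an isopropyl ether. H-C2-O1-C8a-C4a-C4 is a 1,5 array, the two ortho neighbours twist that C-H over the alkyne, and an ortho-ethynylaryl isopropyl ether already has the oxidation level of a 2,2-dimethyl-2H-chromene.
4. The diyne comes from Colvin homologation of a ring-B aldehyde. That aldehyde is made by Sonogashira union of a ring-B iodide (three steps from 2,6-dihydroxybenzaldehyde) with a ring-A ethynylphenol (three steps from 5-bromo-2,4-dihydroxybenzaldehyde, prenyl group by Stille coupling).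
5. Ring order: rings A and B are bought, then the furan ring, then the pyran ring.

Key step: step 9

Remark on the chemistry: the target has no stereocentre, and its only fixed double-bond geometry (C3=C4 of the pyran ring) is cis by ring constraint, so no stereocontrol is needed. Chromene locants (O1, C2, C3, C4, C4a, C5, C8, C8a) are used for the ring-B part even before the pyran ring exists.

Step 1
Reactants: 1 2,6-dihydroxybenzaldehyde
Product: 2 2,6-dihydroxy-3-iodobenzaldehyde
Conditions: NIS (1.0 equiv), MeCN, 0 °C
Reagents that add atoms: N-iodosuccinimide, O=C1CCC(=O)N1I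
Why: Electrophilic aromatic iodination: C3 and C5 are equivalent and are the only positions ortho or para to both hydroxyl groups and meta to the formyl group, so one equivalent of reagent at 0 °C should stop at the mono-iodide.

Step 2
Reactants: 2 2,6-dihydroxy-3-iodobenzaldehyde
Product: 3 2-hydroxy-3-iodo-6-(triisopropylsilyloxy)benzaldehyde
Conditions: TIPSCl (1.05 equiv), imidazole, DMF, 0 °C
Reagents that add atoms: chlorotriisopropylsilane, CC(C)[Si](Cl)(C(C)C)C(C)C
Why: Site-selective O-silylation: the bulky chlorosilane should take the hydroxyl group next to C5-H, since the other one is wedged between iodine and the formyl group and, being the more acidic, holds the hydrogen bond to the carbonyl oxygen.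

Step 3
Reactants: 3 2-hydroxy-3-iodo-6-(triisopropylsilyloxy)benzaldehyde
Product: 4 3-iodo-2-isopropoxy-6-(triisopropylsilyloxy)benzaldehyde
Conditions: i-PrOH, PPh3, DIAD, THF, 0 °C to 23 °C
Reagents that add atoms: propan-2-ol, CC(C)O
Why: Mitsunobu etherification: the acidic, chelated phenol is a good pronucleophile, its small oxygen centre displaces the activated secondary alcohol by SN2, and the neutral medium spares the aryl silyl ether and the aldehyde.

Step 4
Reactants: 5 5-bromo-2,4-dihydroxybenzaldehyde
Product: 6 5-bromo-2-hydroxy-4-(triisopropylsilyloxy)benzaldehyde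
Conditions: TIPSCl (1.05 equiv), imidazole, DMF, 0 °C to 23 °C
Reagents that add atoms: chlorotriisopropylsilane, CC(C)[Si](Cl)(C(C)C)C(C)C
Why: Site-selective O-silylation, well known for 2,4-dihydroxybenzaldehydes: the 2-hydroxyl group is tied up in the hydrogen bond to the formyl group, so the 4-hydroxyl group reacts.

Step 5
Reactants: 6 5-bromo-2-hydroxy-4-(triisopropylsilyloxy)benzaldehyde
Product: 7 2-hydroxy-5-(3-methylbut-2-enyl)-4-(triisopropylsilyloxy)benzaldehyde
Conditions: tributyl(3-methylbut-2-enyl)stannane, Pd(PPh3)4 (5 mol %), PhMe, 110 °C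
Reagents that add atoms: tributyl(3-methylbut-2-en-1-yl)stannane, CCCC[Sn](CCCC)(CCCC)CC=C(C)C
Why: Stille coupling: zerovalent palladium inserts into the C-Br bond, the prenyl group is transferred from tin, and reductive elimination from the allylpalladium species at its unsubstituted terminus should give the linear prenyl arene under neutral conditions that tolerate phenol, aldehyde and silyl ether.

Step 6
Reactants: 7 2-hydroxy-5-(3-methylbut-2-enyl)-4-(triisopropylsilyloxy)benzaldehyde
Product: 8 2-ethynyl-4-(3-methylbut-2-enyl)-5-(triisopropylsilyloxy)phenol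
Conditions: TMSCHN2 (2.5 equiv), n-BuLi (2.4 equiv), THF, -78 °C to 23 °C; aq NH4Cl
Reagents that add atoms: (trimethylsilyl)diazomethane, C[Si](C)(C)C=[N+]=[N-]
Why: Colvin rearrangement: the first equivalent of the lithiated diazo compound deprotonates the phenol, the second adds to the aldehyde, and Peterson-type loss of silanolate, loss of N2 and a very fast 1,2-hydrogen shift give the terminal alkyne in an aprotic medium that keeps the silyl ether.

Step 7
Reactants: 4 3-iodo-2-isopropoxy-6-(triisopropylsilyloxy)benzaldehyde, 8 2-ethynyl-4-(3-methylbut-2-enyl)-5-(triisopropylsilyloxy)phenol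
Product: 9 3-{[2-hydroxy-5-(3-methylbut-2-enyl)-4-(triisopropylsilyloxy)phenyl]ethynyl}-2-isopropoxy-6-(triisopropylsilyloxy)benzaldehyde
Conditions: PdCl2(PPh3)2 (3 mol %), CuI (5 mol %), Et3N, THF, degassed, 23 °C
Reagents that add atoms: none
Why: Sonogashira coupling: the aryl iodide reacts at room temperature, where the free ortho-alkynylphenol should survive without closing, and the aldehyde, silyl ethers and prenyl group are inert.

Step 8
Reactants: 9 3-{[2-hydroxy-5-(3-methylbut-2-enyl)-4-(triisopropylsilyloxy)phenyl]ethynyl}-2-isopropoxy-6-(triisopropylsilyloxy)benzaldehyde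
Product: 10 2-{[3-ethynyl-2-isopropoxy-4-(triisopropylsilyloxy)phenyl]ethynyl}-4-(3-methylbut-2-enyl)-5-(triisopropylsilyloxy)phenol
Conditions: TMSCHN2 (2.5 equiv), n-BuLi (2.4 equiv), THF, -78 °C to 0 °C; aq NH4Cl
Reagents that add atoms: (trimethylsilyl)diazomethane, C[Si](C)(C)C=[N+]=[N-]
Why: Colvin rearrangement as in step 6: the remote phenol is only deprotonated, the lithium phenoxide does not add to the bridge alkyne at this temperature, and the bulky triisopropylsilyl group should not migrate to the transient benzylic alkoxide.

Step 9
Reactants: 10 2-{[3-ethynyl-2-isopropoxy-4-(triisopropylsilyloxy)phenyl]ethynyl}-4-(3-methylbut-2-enyl)-5-(triisopropylsilyloxy)phenol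
Product: 12 2-[2,2-dimethyl-5-(triisopropylsilyloxy)-2H-chromen-8-yl]-5-(3-methylbut-2-enyl)-6-(triisopropylsilyloxy)benzofuran, via ethynyl-isopropoxy arylbenzofuran 11 (not isolated)
Conditions: [(2,4-(t-Bu)2C6H3O)3P]Au(NCPh)SbF6 (5 mol %), 4 Å MS, ClCH2CH2Cl (0.02 M), 23 °C, then 80 °C
Reagents that add atoms: none
Why: Proposed new method: the cationic monovalent gold complex first activates the bridge alkyne for anti 5-endo-dig addition of the free ring-A phenol followed by protodeauration (a known benzofuran synthesis) to give 11, and on heating it binds the terminal alkyne, slips toward the CH terminus and thereby puts positive charge on the ring-bound alkyne carbon (future C4), which accepts the tertiary hydride of the isopropyl ether in a 1,5-shift through a six-membered transition state. The ion pair so formed, an aryl oxocarbenium ion (its carbon is the future C2) and a styrylgold unit that carries gold on the future C3 cis to ring B because hydride and gold add anti, collapses by C3-C2 bond formation, a 6-endo-trig closure at the oxocarbenium carbon, and loss of the gold cation leaves the C3=C4 double bond, so that the whole step is a redox-neutral isomerization. The closest known reaction types are the Lewis-acid hydride-transfer cyclization of ortho-vinylaryl alkyl ethers to chromans and the gold- or platinum-catalysed 1,5-hydride shift and cyclization of aliphatic alkynyl ethers, and the new element is the pairing of an aryl isopropyl ether as donor with an unactivated arylacetylene as acceptor, which gives the 2H-chromene directly. The step needs the right order and the right acceptor: O-H addition at 23 °C is much faster than any hydride shift, so the bridge alkyne, the only other acceptor within reach of the isopropyl C-H, is consumed before heating, and the benzofuran that it leaves at C8 then buttresses the ether, turns the O1-C2 bond out of the ring-B plane (which frees the oxygen lone pair for the cation) and presses the C-H bond onto the ethynyl group. The Markovnikov polarization of the gold-bound arylacetylene shuts out both flanking oxygens, which could reach only the terminal carbon, the silyl ether at C5 has no hydride to offer, bond formation at C3 instead of C4 is favoured because it leaves a benzylic cation beta to gold, and the prenyl group is safe because the neighbouring oxygen is silylated. No stereocentre is formed.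

Step 10
Reactants: 12 2-[2,2-dimethyl-5-(triisopropylsilyloxy)-2H-chromen-8-yl]-5-(3-methylbut-2-enyl)-6-(triisopropylsilyloxy)benzofuran
Product: 13 kanzonol V
Conditions: TBAF (2.5 equiv), AcOH (2.5 equiv), THF, 0 °C
Reagents that add atoms: none
Why: Fluoride cleavage of aryl silyl ethers: buffered fluoride removes both groups at 0 °C without strong acid, so neither the 2H-chromene nor the ortho-prenylphenol can cyclize or isomerize.

**Compound list**
1 | 2,6-dihydroxybenzaldehyde | O=Cc1c(O)cccc1O | starting material
2 | 2,6-dihydroxy-3-iodobenzaldehyde | O=Cc1c(O)ccc(I)c1O | intermediate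
3 | 2-hydroxy-3-iodo-6-(triisopropylsilyloxy)benzaldehyde | O=Cc1c(O[Si](C(C)C)(C(C)C)C(C)C)ccc(I)c1O | intermediate
4 | 3-iodo-2-isopropoxy-6-(triisopropylsilyloxy)benzaldehyde | O=Cc1c(O[Si](C(C)C)(C(C)C)C(C)C)ccc(I)c1OC(C)C | intermediate
5 | 5-bromo-2,4-dihydroxybenzaldehyde | O=Cc1cc(Br)c(O)cc1O | starting material
6 | 5-bromo-2-hydroxy-4-(triisopropylsilyloxy)benzaldehyde | O=Cc1cc(Br)c(O[Si](C(C)C)(C(C)C)C(C)C)cc1O | intermediate
7 | 2-hydroxy-5-(3-methylbut-2-enyl)-4-(triisopropylsilyloxy)benzaldehyde | O=Cc1cc(CC=C(C)C)c(O[Si](C(C)C)(C(C)C)C(C)C)cc1O | intermediate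
8 | 2-ethynyl-4-(3-methylbut-2-enyl)-5-(triisopropylsilyloxy)phenol | C#Cc1cc(CC=C(C)C)c(O[Si](C(C)C)(C(C)C)C(C)C)cc1O | intermediate
9 | 3-{[2-hydroxy-5-(3-methylbut-2-enyl)-4-(triisopropylsilyloxy)phenyl]ethynyl}-2-isopropoxy-6-(triisopropylsilyloxy)benzaldehyde | O=Cc1c(O[Si](C(C)C)(C(C)C)C(C)C)ccc(C#Cc2cc(CC=C(C)C)c(O[Si](C(C)C)(C(C)C)C(C)C)cc2O)c1OC(C)C | intermediate
10 | 2-{[3-ethynyl-2-isopropoxy-4-(triisopropylsilyloxy)phenyl]ethynyl}-4-(3-methylbut-2-enyl)-5-(triisopropylsilyloxy)phenol | C#Cc1c(O[Si](C(C)C)(C(C)C)C(C)C)ccc(C#Cc2cc(CC=C(C)C)c(O[Si](C(C)C)(C(C)C)C(C)C)cc2O)c1OC(C)C | intermediate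
11 | 2-[3-ethynyl-2-isopropoxy-4-(triisopropylsilyloxy)phenyl]-5-(3-methylbut-2-enyl)-6-(triisopropylsilyloxy)benzofuran | C#Cc1c(O[Si](C(C)C)(C(C)C)C(C)C)ccc(-c2cc3cc(CC=C(C)C)c(O[Si](C(C)C)(C(C)C)C(C)C)cc3o2)c1OC(C)C | intermediate
12 | 2-[2,2-dimethyl-5-(triisopropylsilyloxy)-2H-chromen-8-yl]-5-(3-methylbut-2-enyl)-6-(triisopropylsilyloxy)benzofuran | CC(C)=CCc1cc2cc(-c3ccc(O[Si](C(C)C)(C(C)C)C(C)C)c4c3OC(C)(C)C=C4)oc2cc1O[Si](C(C)C)(C(C)C)C(C)C | intermediate
13 | kanzonol V, 8-[6-hydroxy-5-(3-methylbut-2-enyl)benzofuran-2-yl]-2,2-dimethyl-2H-chromen-5-ol | CC(C)=CCc1cc2cc(-c3ccc(O)c4c3OC(C)(C)C=C4)oc2cc1O | target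

**Step count**
Total step count: 10. Longest linear sequence: 7 (steps 1-3 or steps 4-6, then steps 7-10).

**Steps most likely to fail**

Step 9. The hydride transfer from an aryl ether may be too slow, so that hydration or oligomerization of the terminal alkyne takes over. The oxocarbenium ion may also lose a proton, or be captured by the nucleophilic C-3 of the new benzofuran, before the vinylgold carbon reaches it.

The fallback sets out from 3 and 8 and comes back at 12, and it builds the pyran ring first by known chemistry. A Petasis borono-Mannich condensation of 3 with (2-methylprop-1-en-1-yl)boronic acid and dibenzylamine (dioxane, 90 °C) is followed by thermal loss of the amine and oxa-6π electrocyclization of the ortho-quinone methide. This should give 8-iodo-2,2-dimethyl-5-(triisopropylsilyloxy)-2H-chromene F1. Sonogashira coupling of F1 with 8 (PdCl2(PPh3)2, CuI, Et3N, DMF, 23 °C, then 70 °C) gives 2-{[2,2-dimethyl-5-(triisopropylsilyloxy)-2H-chromen-8-yl]ethynyl}-4-(3-methylbut-2-enyl)-5-(triisopropylsilyloxy)phenol F2. F2 closes in the same flask by 5-endo-dig addition of the phenol to give 12.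

Step 8. Addition to an aldehyde flanked by two ortho oxygen substituents may be sluggish. Transfer of the silyl group from the phenol oxygen to the benzylic alkoxide would also stop the Peterson-type elimination.

The fallback sets out from 9 and comes back at 10 by a Corey-Fuchs sequence that passes through no alkoxide. Ramirez olefination (CBr4, PPh3, CH2Cl2, 0 °C) gives 2-{[3-(2,2-dibromovinyl)-2-isopropoxy-4-(triisopropylsilyloxy)phenyl]ethynyl}-4-(3-methylbut-2-enyl)-5-(triisopropylsilyloxy)phenol F3. Treatment of F3 with n-BuLi (3.3 equiv, THF, -78 °C) brings about bromine-lithium exchange and Fritsch-Buttenberg-Wiechell rearrangement. Aqueous quench then gives 10.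

Step 2. Silylation may not discriminate well enough between the two hydroxyl groups, because the more hindered one is also the more acidic.

The fallback sets out from 1 and comes back at 3 by reversing the order, which moves the selectivity question from oxygen to carbon. Monosilylation of the symmetric diol 1 (TIPSCl, 1.0 equiv, imidazole, DMF, 0 °C) gives 2-hydroxy-6-(triisopropylsilyloxy)benzaldehyde F4. Iodination of F4 (NIS, MeCN, 0 °C) should then go ortho to the free hydroxyl group and para to the silyl ether, because the bulky silyl group shields the other activated position. The product is 3.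

**Further compounds**
F1 | step 9 | 8-iodo-2,2-dimethyl-5-(triisopropylsilyloxy)-2H-chromene | CC1(C)C=Cc2c(O[Si](C(C)C)(C(C)C)C(C)C)ccc(I)c2O1
F2 | step 9 | 2-{[2,2-dimethyl-5-(triisopropylsilyloxy)-2H-chromen-8-yl]ethynyl}-4-(3-methylbut-2-enyl)-5-(triisopropylsilyloxy)phenol | CC(C)=CCc1cc(C#Cc2ccc(O[Si](C(C)C)(C(C)C)C(C)C)c3C=CC(C)(C)Oc23)c(O)cc1O[Si](C(C)C)(C(C)C)C(C)C
F3 | step 8 | 2-{[3-(2,2-dibromovinyl)-2-isopropoxy-4-(triisopropylsilyloxy)phenyl]ethynyl}-4-(3-methylbut-2-enyl)-5-(triisopropylsilyloxy)phenol | BrC(Br)=Cc1c(O[Si](C(C)C)(C(C)C)C(C)C)ccc(C#Cc2cc(CC=C(C)C)c(O[Si](C(C)C)(C(C)C)C(C)C)cc2O)c1OC(C)C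
F4 | step 2 | 2-hydroxy-6-(triisopropylsilyloxy)benzaldehyde | O=Cc1c(O)cccc1O[Si](C(C)C)(C(C)C)C(C)C
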